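**Retrosynthetic overview**

1. The target is a flavone with 5-OH, 7-OMe and 8-prenyl on ring A and a 4-hydroxy-2-methoxyphenyl ring B; it has no stereocenter. The last operations are removal of a 4'-O-methoxymethyl group and, before it, transfer of a prenyl group from O5 to C8 by a Claisen shift to C6 followed by a Cope shift to C8.
2. Ring C (O1, C2, C3, C4, C4a, C8a) is cut into three pieces: an aryl iodide (ring A, iodine on C4a), carbon monoxide (C4) and an arylacetylene (C3, C2, ring B). One operation forms C4a–C4, C4–C3 and O1–C2.
3. The strategy rests on this feature: C4 lies between C4a and C3, and C4a is flanked by the two oxygen-bearing carbons C5 and C8a, which are equivalent (mirror plane through C4a and C7) as long as C8 is unsubstituted. A symmetric, unprotected 2-iodo-5-methoxyresorcinol can therefore be used, and the prenyl group has to come after ring closure.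
4. The iodide comes from 5-methoxyresorcinol (bis-acetal, lithiation between the acetals, iodine, deprotection); the alkyne comes from 4-hydroxy-2-methoxybenzaldehyde (acetal, one-carbon homologation).
5. Ring order: rings A and B are bought; ring C is the only ring formed (step 6).

Key step: step 6

Remark: flavone numbering is used for ring atoms (ring B positions primed). Eu(fod)3 stands for tris(6,6,7,7,8,8,8-heptafluoro-2,2-dimethyloctane-3,5-dionato)europium, a complex of trivalent europium.

**Route**

Step 1
Reactants: 1 5-methoxyresorcinol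
Product: 2 1-methoxy-3,5-bis(methoxymethoxy)benzene
Conditions: NaH, MOMCl, DMF, 0 °C → rt
Reagents that add atoms: chloromethyl methyl ether (MOMCl), COCCl
Why: Williamson-type O-alkylation of the bis-phenoxide by the reactive α-chloro ether should give the bis-acetal, which masks the phenols and supplies the two directing groups for the next step.

Step 2
Reactants: 2 1-methoxy-3,5-bis(methoxymethoxy)benzene
Product: 4 2-iodo-5-methoxy-1,3-bis(methoxymethoxy)benzene, via aryllithium 3 (not isolated)
Conditions: n-BuLi, THF, 0 °C; then iodine, −78 °C → rt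
Reagents that add atoms: iodine, [I][I]
Why: Directed ortho-metalation should take place at the carbon between the two methoxymethoxy groups, where both acetal oxygens hold lithium (a stronger pair of directors than acetal plus methyl ether), and the aryllithium is trapped by iodine in an electrophilic quench.

Step 3
Reactants: 4 2-iodo-5-methoxy-1,3-bis(methoxymethoxy)benzene
Product: 5 2-iodo-5-methoxybenzene-1,3-diol
Conditions: HCl (1.25 M in MeOH), 0 °C → rt
Reagents that add atoms: none
Why: Acid-catalysed transacetalisation to methanol cleaves both phenolic methoxymethyl ethers, and the conditions are kept cold and dilute because the electron-rich aryl iodide can lose iodine by ipso protonation.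

Step 4
Reactants: 6 4-hydroxy-2-methoxybenzaldehyde
Product: 7 2-methoxy-4-(methoxymethoxy)benzaldehyde
Conditions: MOMCl, i-Pr2NEt, CH2Cl2, 0 °C → rt
Reagents that add atoms: chloromethyl methyl ether (MOMCl), COCCl
Why: O-Alkylation of the acidic para-formyl phenol by the α-chloro ether under amine base should proceed cleanly and leaves the aldehyde untouched.

Step 5
Reactants: 7 2-methoxy-4-(methoxymethoxy)benzaldehyde
Product: 8 1-ethynyl-2-methoxy-4-(methoxymethoxy)benzene
Conditions: dimethyl (1-diazo-2-oxopropyl)phosphonate, K2CO3, MeOH, rt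
Reagents that add atoms: dimethyl (1-diazo-2-oxopropyl)phosphonate (Ohira–Bestmann reagent), CC(=O)C(=[N+]=[N-])P(=O)(OC)OC
Why: Seyferth–Gilbert homologation in the Ohira–Bestmann form: methoxide removes the acetyl group of the reagent, the diazophosphonate anion olefinates the aldehyde, and loss of nitrogen with a 1,2-hydrogen shift gives the terminal alkyne under conditions mild enough for the acetal.

Step 6
Reactants: 5 2-iodo-5-methoxybenzene-1,3-diol; 8 1-ethynyl-2-methoxy-4-(methoxymethoxy)benzene; 9 carbon monoxide
Product: 12 5-hydroxy-7-methoxy-2-[2-methoxy-4-(methoxymethoxy)phenyl]chromen-4-one, via ynone 10 (not isolated), via β-aminoenone 11 (not isolated)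
Conditions: PdCl2(PPh3)2 (5 mol %), CO (20 atm), Et2NH, 120 °C
Reagents that add atoms: none
Why: Zerovalent palladium generated in the flask from PdCl2(PPh3)2 inserts into the carbon–iodine bond of 5, CO insertion gives the aroyl complex of divalent palladium, and amine-assisted transfer of the acetylide of 8 followed by reductive elimination gives ynone 10 (bonds C4a–C4 and C4–C3); this is the known carbonylative Sonogashira coupling and annulation of ortho-iodophenols with terminal alkynes in a secondary amine. Diethylamine then adds to the ynone in conjugate fashion to give β-aminoenone 11, and a phenol oxygen attacks the amine-bearing carbon C2 and expels diethylamine, so ring C closes by a net 6-endo addition–elimination (bond O1–C2). No stereocenter is formed. The step needs three selectivities: CO insertion has to outrun direct alkynylation of the aryl complex, which the electron-rich aryl group, the absence of copper and the CO pressure favour; the aroyl complex has to take the alkyne and not the amine, which is the known behaviour of this catalyst system in diethylamine; and the closure has to be six-membered and not five-membered (aurone), which the amine adduct secures because the carbon next to the carbonyl is no longer electrophilic once the enaminone has formed. Which hydroxyl closes the ring is of no consequence, because ring A of 5 has a mirror plane through the iodinated carbon and the methoxy-bearing carbon, so both oxygens lead to the same 5-hydroxy-7-methoxyflavone and the phenols need no protection.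

Step 7
Reactants: 12 5-hydroxy-7-methoxy-2-[2-methoxy-4-(methoxymethoxy)phenyl]chromen-4-one; 13 prenyl bromide
Product: 14 7-methoxy-2-[2-methoxy-4-(methoxymethoxy)phenyl]-5-[(3-methylbut-2-en-1-yl)oxy]chromen-4-one
Conditions: K2CO3, DMF, 50 °C
Reagents that add atoms: none
Why: Williamson etherification of the only free phenol; the hydrogen-bonded 5-hydroxyl is a weak nucleophile but should be alkylated by the reactive allylic bromide in a polar aprotic solvent, where attack through oxygen is favoured over attack through carbon.

Step 8
Reactants: 14 7-methoxy-2-[2-methoxy-4-(methoxymethoxy)phenyl]-5-[(3-methylbut-2-en-1-yl)oxy]chromen-4-one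
Product: 17 5-hydroxy-7-methoxy-2-[2-methoxy-4-(methoxymethoxy)phenyl]-8-(3-methylbut-2-en-1-yl)chromen-4-one, via ortho-dienone 15 (not isolated), via para-dienone 16 (not isolated)
Conditions: Eu(fod)3 (10 mol %), NaHCO3, PhCl, 85 °C
Reagents that add atoms: none
Why: Tandem aromatic Claisen–Cope rearrangement: the Lewis-acidic europium complex binds the C4 carbonyl and the ether oxygen and lowers the barrier of the [3,3] shift to C6 (the only free ortho position), and the 1,5-diene of dienone 15 (C6 substituent and C7=C8) should undergo a second [3,3] shift to C8 before it enolises, which relieves the crowding between O5 and the 7-methoxy group and returns the linear prenyl group; enolisation of 16 restores ring A, and the sp3 centres of 15 and 16 are transient, so no stereocenter remains.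

Step 9
Reactants: 17 5-hydroxy-7-methoxy-2-[2-methoxy-4-(methoxymethoxy)phenyl]-8-(3-methylbut-2-en-1-yl)chromen-4-one
Product: 18 target
Conditions: HCl (1.25 M in MeOH), rt → 40 °C
Reagents that add atoms: none
Why: Acid-catalysed methanolysis of the phenolic methoxymethyl acetal under mild conditions should spare the trisubstituted alkene, and because C7 carries a methyl ether no hydroxyl flanks the prenyl group, so acid-induced chroman formation is excluded.

**Compound list**

1 | 5-methoxyresorcinol (5-methoxybenzene-1,3-diol) | COc1cc(O)cc(O)c1 | starting material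
2 | 1-methoxy-3,5-bis(methoxymethoxy)benzene | COCOc1cc(OC)cc(OCOC)c1 | intermediate
3 | [4-methoxy-2,6-bis(methoxymethoxy)phenyl]lithium | [Li]c1c(OCOC)cc(OC)cc1OCOC | intermediate
4 | 2-iodo-5-methoxy-1,3-bis(methoxymethoxy)benzene | COCOc1cc(OC)cc(OCOC)c1I | intermediate
5 | 2-iodo-5-methoxybenzene-1,3-diol | COc1cc(O)c(I)c(O)c1 | intermediate
6 | 4-hydroxy-2-methoxybenzaldehyde | COc1cc(O)ccc1C=O | starting material
7 | 2-methoxy-4-(methoxymethoxy)benzaldehyde | COCOc1ccc(C=O)c(OC)c1 | intermediate
8 | 1-ethynyl-2-methoxy-4-(methoxymethoxy)benzene | COCOc1ccc(C#C)c(OC)c1 | intermediate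
9 | carbon monoxide | [C-]#[O+] | starting material
10 | 1-(2,6-dihydroxy-4-methoxyphenyl)-3-[2-methoxy-4-(methoxymethoxy)phenyl]prop-2-yn-1-one | COCOc1ccc(C#CC(=O)c2c(O)cc(OC)cc2O)c(OC)c1 | intermediate
11 | (E)-3-(diethylamino)-1-(2,6-dihydroxy-4-methoxyphenyl)-3-[2-methoxy-4-(methoxymethoxy)phenyl]prop-2-en-1-one (drawn as the expected E isomer; either geometry can close) | CCN(CC)/C(c1ccc(OCOC)cc1OC)=C/C(=O)c1c(O)cc(OC)cc1O | intermediate
12 | 5-hydroxy-7-methoxy-2-[2-methoxy-4-(methoxymethoxy)phenyl]chromen-4-one | COCOc1ccc(-c2cc(=O)c3c(O)cc(OC)cc3o2)c(OC)c1 | intermediate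
13 | prenyl bromide (1-bromo-3-methylbut-2-ene) | CC(C)=CCBr | starting material
14 | 7-methoxy-2-[2-methoxy-4-(methoxymethoxy)phenyl]-5-[(3-methylbut-2-en-1-yl)oxy]chromen-4-one | COCOc1ccc(-c2cc(=O)c3c(OCC=C(C)C)cc(OC)cc3o2)c(OC)c1 | intermediate
15 | 7-methoxy-2-[2-methoxy-4-(methoxymethoxy)phenyl]-6-(2-methylbut-3-en-2-yl)-6H-chromene-4,5-dione (racemic at C6, transient) | COCOc1ccc(C2=CC(=O)C3=C(O2)C=C(OC)C(C(C)(C)C=C)C3=O)c(OC)c1 | intermediate
16 | 7-methoxy-2-[2-methoxy-4-(methoxymethoxy)phenyl]-8-(3-methylbut-2-en-1-yl)-8H-chromene-4,5-dione (racemic at C8, transient) | COCOc1ccc(C2=CC(=O)C3=C(O2)C(CC=C(C)C)C(OC)=CC3=O)c(OC)c1 | intermediate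
17 | 5-hydroxy-7-methoxy-2-[2-methoxy-4-(methoxymethoxy)phenyl]-8-(3-methylbut-2-en-1-yl)chromen-4-one | COCOc1ccc(-c2cc(=O)c3c(O)cc(OC)c(CC=C(C)C)c3o2)c(OC)c1 | intermediate
18 | 5-hydroxy-2-(4-hydroxy-2-methoxyphenyl)-7-methoxy-8-(3-methylbut-2-en-1-yl)chromen-4-one | COc1cc(O)ccc1-c1cc(=O)c2c(O)cc(OC)c(CC=C(C)C)c2o1 | target

**Step count and risks**

Total steps: 9. Longest linear sequence: 7 steps (steps 1, 2, 3, 6, 7, 8, 9); the alkyne arm (steps 4 and 5) joins at step 6.

Steps most likely to fail:

1. Step 6. Oxidative addition at the doubly ortho-substituted, electron-rich carbon–iodine bond may be slow, so that reductive loss of iodine, direct alkynylation without CO uptake, or capture of the aroyl complex by the amine competes with the annulation. Fallback (sets out from 2 and 8, returns at 12): aryllithium 3, made from 2 as in step 2, would be quenched with DMF to give 4-methoxy-2,6-bis(methoxymethoxy)benzaldehyde F1. The lithium acetylide of 8 (n-BuLi, THF, −78 °C) would add to F1 to give racemic 1-[4-methoxy-2,6-bis(methoxymethoxy)phenyl]-3-[2-methoxy-4-(methoxymethoxy)phenyl]prop-2-yn-1-ol F2, and MnO2 in CH2Cl2 would oxidise this to 1-[4-methoxy-2,6-bis(methoxymethoxy)phenyl]-3-[2-methoxy-4-(methoxymethoxy)phenyl]prop-2-yn-1-one F3. Methanolic HCl would remove all three acetals to give 1-(2,6-dihydroxy-4-methoxyphenyl)-3-(4-hydroxy-2-methoxyphenyl)prop-2-yn-1-one F4, which may begin to close under the acid and would be closed fully by Et2NH in EtOH (amine adduct, 6-endo) to 5-hydroxy-2-(4-hydroxy-2-methoxyphenyl)-7-methoxychromen-4-one F5. Selective acetal formation at the non-chelated 4'-hydroxyl (MOMCl, i-Pr2NEt, CH2Cl2, 0 °C) would return 12.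

2. Step 8. The Claisen intermediate may enolise before the Cope shift, leaving the reversed prenyl group at C6, or the allyl group may ionise and migrate to C6 or be lost. Fallback (sets out from 12, returns at 18): the 5-hydroxyl would be capped (NaH, MOMCl, DMF) to give 7-methoxy-5-(methoxymethoxy)-2-[2-methoxy-4-(methoxymethoxy)phenyl]chromen-4-one F6. Electrophilic iodination with N-iodosuccinimide in DMF is expected at C8, the position preferred in 5,7-dialkoxyflavones, to give 8-iodo-7-methoxy-5-(methoxymethoxy)-2-[2-methoxy-4-(methoxymethoxy)phenyl]chromen-4-one F7. Stille coupling with tributyl(3-methylbut-2-en-1-yl)stannane (Pd(PPh3)4, DMF, 90 °C) would give 7-methoxy-5-(methoxymethoxy)-2-[2-methoxy-4-(methoxymethoxy)phenyl]-8-(3-methylbut-2-en-1-yl)chromen-4-one F8. Methanolic HCl would then remove both acetals and give 18 directly.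

3. Step 3. Acid may cause loss or migration of iodine by ipso protonation of the very electron-rich ring during acetal cleavage. Fallback (sets out from 1, returns at 5): direct electrophilic iodination of unprotected 1 with iodine and NaHCO3 in H2O–THF at 0 °C, where the phenoxide is expected to react at the carbon between the two hydroxyls, as resorcinol itself does; no acid and no protecting group are involved, and no new compound is formed.

**Further compounds**

F1 | step 6 | 4-methoxy-2,6-bis(methoxymethoxy)benzaldehyde | COCOc1cc(OC)cc(OCOC)c1C=O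
F2 | step 6 | 1-[4-methoxy-2,6-bis(methoxymethoxy)phenyl]-3-[2-methoxy-4-(methoxymethoxy)phenyl]prop-2-yn-1-ol (racemic) | COCOc1ccc(C#CC(O)c2c(OCOC)cc(OC)cc2OCOC)c(OC)c1
F3 | step 6 | 1-[4-methoxy-2,6-bis(methoxymethoxy)phenyl]-3-[2-methoxy-4-(methoxymethoxy)phenyl]prop-2-yn-1-one | COCOc1ccc(C#CC(=O)c2c(OCOC)cc(OC)cc2OCOC)c(OC)c1
F4 | step 6 | 1-(2,6-dihydroxy-4-methoxyphenyl)-3-(4-hydroxy-2-methoxyphenyl)prop-2-yn-1-one | COc1cc(O)ccc1C#CC(=O)c1c(O)cc(OC)cc1O
F5 | step 6 | 5-hydroxy-2-(4-hydroxy-2-methoxyphenyl)-7-methoxychromen-4-one | COc1cc(O)ccc1-c1cc(=O)c2c(O)cc(OC)cc2o1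
F6 | step 8 | 7-methoxy-5-(methoxymethoxy)-2-[2-methoxy-4-(methoxymethoxy)phenyl]chromen-4-one | COCOc1ccc(-c2cc(=O)c3c(OCOC)cc(OC)cc3o2)c(OC)c1
F7 | step 8 | 8-iodo-7-methoxy-5-(methoxymethoxy)-2-[2-methoxy-4-(methoxymethoxy)phenyl]chromen-4-one | COCOc1ccc(-c2cc(=O)c3c(OCOC)cc(OC)c(I)c3o2)c(OC)c1
F8 | step 8 | 7-methoxy-5-(methoxymethoxy)-2-[2-methoxy-4-(methoxymethoxy)phenyl]-8-(3-methylbut-2-en-1-yl)chromen-4-one | COCOc1ccc(-c2cc(=O)c3c(OCOC)cc(OC)c(CC=C(C)C)c3o2)c(OC)c1
F0 | step 3 | none | none
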